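**Retrosynthetic overview**

1. Target 16 ← chloro-diol 15 by double Appel bromination (primary CH2Br; ring allylic C–Br with inversion). 15 ← ketone 12 by CBS reduction and stereoinvertive allylic chlorination.
2. Ketone 12 ← vinyl bromide 8 (Br–Li exchange, acylation with Weinreb amide 9). 8 ← 2-bromo-enone 6 by 1,2-reduction and silylation.
3. Key disconnection: the cyclohexenone ring of 6 ← the cyclopentene ring of silyl enol ether 4, by dibromocarbene addition and electrocyclic opening of the fused cyclopropane (one-carbon ring expansion, strain release).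
4. Enabling feature: the ring segment CMe2–CH(Br)–C(side chain)=CH of the target. Its CH(Br) carbon is the ketone carbon of cyclopentanone 3 and is flanked by the quaternary CMe2 carbon, so 3 can enolise to one side only. The unit CH(Br)–C=CH then maps onto the three cyclopropane carbons of a bicyclo[3.1.0]hexane, with the carbene carbon becoming the side-chain-bearing alkene carbon.
5. Ring order: cyclopentane (bought as dione 1; C–Cl centre set by CBS desymmetrisation and inversion) → transient bicyclo[3.1.0]hexane 5 → cyclohexene. The ring expansion is the only ring-forming event.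

Key step: step 4

Remark: the ring carbinol carbon keeps one configuration from step 5 to step 10; its CIP letter changes between compounds only because the priorities of its neighbours change.

**Route**

Step 1
Reactants: 1 2,2-dimethylcyclopentane-1,3-dione
Product: 2 (R)-3-hydroxy-2,2-dimethylcyclopentan-1-one
Conditions: (S)-1-methyl-3,3-diphenyltetrahydro-1H,3H-pyrrolo[1,2-c][1,3,2]oxazaborole (0.2 equiv), catecholborane (1.1 equiv), toluene, −60 °C; aq. NaOH work-up
Reagents that add atoms: none
Why: Corey–Bakshi–Shibata reduction used as enantioselective desymmetrisation of the prochiral 1,3-dione; with the quaternary carbon as the large and the ring CH2 as the small substituent the (S)-catalyst should give the (R)-carbinol at whichever carbonyl reacts, and one equivalent of hydride at low temperature limits over-reduction.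

Step 2
Reactants: 2 (R)-3-hydroxy-2,2-dimethylcyclopentan-1-one
Product: 3 (S)-3-chloro-2,2-dimethylcyclopentan-1-one
Conditions: PPh3, CCl4, MeCN, 60 °C
Reagents that add atoms: carbon tetrachloride ClC(Cl)(Cl)Cl
Why: Appel reaction; SN2 displacement with inversion at the cyclopentyl carbinol carbon turns the (R)-alcohol into the (S)-chloride, and the β-carbonyl group disfavours ionisation and Wagner–Meerwein shift at this neopentyl-type centre.

Step 3
Reactants: 3 (S)-3-chloro-2,2-dimethylcyclopentan-1-one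
Product: 4 (S)-[(4-chloro-5,5-dimethylcyclopent-1-en-1-yl)oxy]trimethylsilane
Conditions: TMSOTf, Et3N, CH2Cl2, 0 °C
Reagents that add atoms: trimethylsilyl trifluoromethanesulfonate C[Si](C)(C)OS(=O)(=O)C(F)(F)F
Why: Silyl enol ether formation by soft enolisation; only the CH2 side can enolise because the other α-carbon is quaternary, and no strong base is present that could attack the chloride.

Step 4
Reactants: 4 (S)-[(4-chloro-5,5-dimethylcyclopent-1-en-1-yl)oxy]trimethylsilane
Product: 6 (S)-2-bromo-5-chloro-6,6-dimethylcyclohex-2-en-1-one, via dibromocyclopropane 5 (not isolated)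
Conditions: CHBr3, KOtBu, pentane, −30 °C to rt; filter; toluene, 80 °C
Reagents that add atoms: bromoform BrC(Br)Br
Why: Dibromocarbene, made from CHBr3 and KOtBu, adds chemoselectively to the electron-rich enol-ether double bond of 4 in a cheletropic [2+1] cycloaddition to give the siloxy-dibromocyclopropane 5; on warming, the strained ring opens by disrotatory two-electron electrocyclic cleavage of the ring-fusion bond (C1–C5 of the bicyclo[3.1.0]hexane) with loss of the endo bromide (Woodward–Hoffmann–DePuy rule), pushed by the siloxy oxygen, and bromide then removes the silyl group to leave enone 6. The closest known reaction type is the one-carbon ring expansion of cyclic silyl enol ethers to 2-halocycloalk-2-enones with dihalocarbenes. The three-membered ring is closed by carbene [2+1] addition, and the six-membered ring is not closed by a cyclisation but arises from the five-membered ring when the shared cyclopropane bond breaks. No new stereocentre survives: both bridgehead centres of 5 become sp2 in 6, so the facial selectivity of the carbene addition is irrelevant, and the C–Cl centre is not touched. The step needs one site of expansion, and this is secured because the quaternary CMe2 carbon leaves only one enol ether, so the carbene carbon must end between the carbonyl carbon and the old CH2 and become the bromine-bearing C2 of the enone; the salts are filtered off before thermolysis so that 6 never meets base, which guards against vinylogous elimination of HCl.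

Step 5
Reactants: 6 (S)-2-bromo-5-chloro-6,6-dimethylcyclohex-2-en-1-one
Product: 7 (1S,5S)-2-bromo-5-chloro-6,6-dimethylcyclohex-2-en-1-ol
Conditions: NaBH4, CeCl3·7H2O, MeOH, −78 °C
Reagents that add atoms: none
Why: Luche reduction (1,2-selective); axial hydride delivery to the half-chair with equatorial chlorine, anti to the pseudoaxial methyl group, as in the reduction of carvone to cis-carveol, should give the alcohol cis to chlorine (substrate control).

Step 6
Reactants: 7 (1S,5S)-2-bromo-5-chloro-6,6-dimethylcyclohex-2-en-1-ol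
Product: 8 {[(1S,5S)-2-bromo-5-chloro-6,6-dimethylcyclohex-2-en-1-yl]oxy}(tert-butyl)dimethylsilane
Conditions: TBSOTf, 2,6-lutidine, CH2Cl2, 0 °C
Reagents that add atoms: tert-butyldimethylsilyl trifluoromethanesulfonate CC(C)(C)[Si](C)(C)OS(=O)(=O)C(F)(F)F
Why: Silyl ether formation with the reactive silyl triflate, needed for this hindered neopentyl-type allylic alcohol; it masks the hydroxyl for the organolithium step.

Step 7
Reactants: 8 {[(1S,5S)-2-bromo-5-chloro-6,6-dimethylcyclohex-2-en-1-yl]oxy}(tert-butyl)dimethylsilane; 9 2-[(tert-butyldimethylsilyl)oxy]-N-methoxy-N-methylacetamide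
Product: 12 2-[(tert-butyldimethylsilyl)oxy]-1-{(4S,6R)-6-[(tert-butyldimethylsilyl)oxy]-4-chloro-5,5-dimethylcyclohex-1-en-1-yl}ethan-1-one, via vinyllithium 10 (not isolated), via lithium hemiaminal adduct 11 (not isolated)
Conditions: t-BuLi (2.1 equiv), Et2O, −78 °C; then 9, −78 to −20 °C; aq. NH4Cl
Reagents that add atoms: none
Why: Bromine–lithium exchange followed by Weinreb ketone synthesis; the chelated tetrahedral adduct 11 prevents over-addition, and the secondary alkyl chloride and the silyl ether should be inert at −78 °C.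

Step 8
Reactants: 12 2-[(tert-butyldimethylsilyl)oxy]-1-{(4S,6R)-6-[(tert-butyldimethylsilyl)oxy]-4-chloro-5,5-dimethylcyclohex-1-en-1-yl}ethan-1-one
Product: 13 (1R)-2-[(tert-butyldimethylsilyl)oxy]-1-{(4S,6R)-6-[(tert-butyldimethylsilyl)oxy]-4-chloro-5,5-dimethylcyclohex-1-en-1-yl}ethan-1-ol
Conditions: (R)-1-methyl-3,3-diphenyltetrahydro-1H,3H-pyrrolo[1,2-c][1,3,2]oxazaborole (0.5 equiv), catecholborane, toluene, −78 °C; aq. NaOH work-up
Reagents that add atoms: none
Why: Corey–Bakshi–Shibata reduction, 1,2-selective on the enone; with the α-branched alkenyl group as the large and CH2OTBS as the small substituent the (R)-catalyst should give the (R)-carbinol (catalyst control).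

Step 9
Reactants: 13 (1R)-2-[(tert-butyldimethylsilyl)oxy]-1-{(4S,6R)-6-[(tert-butyldimethylsilyl)oxy]-4-chloro-5,5-dimethylcyclohex-1-en-1-yl}ethan-1-ol
Product: 14 tert-butyl{[(1S,5S)-2-{(1S)-2-[(tert-butyldimethylsilyl)oxy]-1-chloroethyl}-5-chloro-6,6-dimethylcyclohex-2-en-1-yl]oxy}dimethylsilane
Conditions: PPh3, hexachloroacetone, CH2Cl2, −20 to 0 °C
Reagents that add atoms: hexachloroacetone ClC(Cl)(Cl)C(=O)C(Cl)(Cl)Cl
Why: Appel-type deoxychlorination with PPh3/hexachloroacetone, the variant that converts secondary allylic alcohols into chlorides by SN2 with inversion and little allylic transposition; inversion turns the (R)-alcohol into the (S)-chloride, and no vicinal halogen is present that could participate.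

Step 10
Reactants: 14 tert-butyl{[(1S,5S)-2-{(1S)-2-[(tert-butyldimethylsilyl)oxy]-1-chloroethyl}-5-chloro-6,6-dimethylcyclohex-2-en-1-yl]oxy}dimethylsilane
Product: 15 (1S,5S)-5-chloro-2-[(1S)-1-chloro-2-hydroxyethyl]-6,6-dimethylcyclohex-2-en-1-ol
Conditions: HF·pyridine, THF/pyridine, 0 °C to rt
Reagents that add atoms: none
Why: Fluoride-mediated desilylation of both silyl ethers under buffered acidic conditions, chosen because basic fluoride could close the chlorohydrin to an epoxide or eliminate the allylic chloride.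

Step 11
Reactants: 15 (1S,5S)-5-chloro-2-[(1S)-1-chloro-2-hydroxyethyl]-6,6-dimethylcyclohex-2-en-1-ol
Product: 16 (4S,6R)-6-bromo-1-[(1S)-2-bromo-1-chloroethyl]-4-chloro-5,5-dimethylcyclohex-1-ene
Conditions: PPh3 (4 equiv), CBr4 (4 equiv), CH2Cl2, −20 to 0 °C, diol added to the preformed reagent
Reagents that add atoms: carbon tetrabromide BrC(Br)(Br)Br
Why: Double Appel bromination; the primary alcohol is displaced by SN2 and the ring allylic alcohol with inversion, which should convert the alcohol cis to chlorine into the bromide trans to chlorine, i.e. the (R)-configured C–Br centre, while inverse addition to excess reagent activates both hydroxyls at once so that neither is left free to close a cyclic ether.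

**Compound list**

1 | 2,2-dimethylcyclopentane-1,3-dione | CC1(C)C(=O)CCC1=O | starting material
2 | (R)-3-hydroxy-2,2-dimethylcyclopentan-1-one | CC1(C)[C@H](O)CCC1=O | intermediate
3 | (S)-3-chloro-2,2-dimethylcyclopentan-1-one | CC1(C)[C@@H](Cl)CCC1=O | intermediate
4 | (S)-[(4-chloro-5,5-dimethylcyclopent-1-en-1-yl)oxy]trimethylsilane | CC1(C)[C@@H](Cl)CC=C1O[Si](C)(C)C | intermediate
5 | (1R,3S,5S)-6,6-dibromo-3-chloro-2,2-dimethyl-1-[(trimethylsilyl)oxy]bicyclo[3.1.0]hexane (cyclopropane anti to chlorine drawn; the syn isomer gives the same product) | CC1(C)[C@@H](Cl)C[C@@H]2C(Br)(Br)[C@]12O[Si](C)(C)C | intermediate (not isolated)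
6 | (S)-2-bromo-5-chloro-6,6-dimethylcyclohex-2-en-1-one | CC1(C)[C@@H](Cl)CC=C(Br)C1=O | intermediate
7 | (1S,5S)-2-bromo-5-chloro-6,6-dimethylcyclohex-2-en-1-ol (OH cis to Cl) | CC1(C)[C@@H](Cl)CC=C(Br)[C@H]1O | intermediate
8 | {[(1S,5S)-2-bromo-5-chloro-6,6-dimethylcyclohex-2-en-1-yl]oxy}(tert-butyl)dimethylsilane | CC1(C)[C@@H](Cl)CC=C(Br)[C@H]1O[Si](C)(C)C(C)(C)C | intermediate
9 | 2-[(tert-butyldimethylsilyl)oxy]-N-methoxy-N-methylacetamide | CON(C)C(=O)CO[Si](C)(C)C(C)(C)C | starting material
10 | {(4S,6R)-6-[(tert-butyldimethylsilyl)oxy]-4-chloro-5,5-dimethylcyclohex-1-en-1-yl}lithium | CC1(C)[C@@H](Cl)CC=C([Li])[C@H]1O[Si](C)(C)C(C)(C)C | intermediate (not isolated)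
11 | lithium 2-[(tert-butyldimethylsilyl)oxy]-1-{(4S,6R)-6-[(tert-butyldimethylsilyl)oxy]-4-chloro-5,5-dimethylcyclohex-1-en-1-yl}-1-[methoxy(methyl)amino]ethan-1-olate (hemiaminal carbon not controlled) | CC1(C)[C@@H](Cl)CC=C(C(O[Li])(CO[Si](C)(C)C(C)(C)C)N(C)OC)[C@H]1O[Si](C)(C)C(C)(C)C | intermediate (not isolated)
12 | 2-[(tert-butyldimethylsilyl)oxy]-1-{(4S,6R)-6-[(tert-butyldimethylsilyl)oxy]-4-chloro-5,5-dimethylcyclohex-1-en-1-yl}ethan-1-one | CC1(C)[C@@H](Cl)CC=C(C(=O)CO[Si](C)(C)C(C)(C)C)[C@H]1O[Si](C)(C)C(C)(C)C | intermediate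
13 | (1R)-2-[(tert-butyldimethylsilyl)oxy]-1-{(4S,6R)-6-[(tert-butyldimethylsilyl)oxy]-4-chloro-5,5-dimethylcyclohex-1-en-1-yl}ethan-1-ol | CC1(C)[C@@H](Cl)CC=C([C@@H](O)CO[Si](C)(C)C(C)(C)C)[C@H]1O[Si](C)(C)C(C)(C)C | intermediate
14 | tert-butyl{[(1S,5S)-2-{(1S)-2-[(tert-butyldimethylsilyl)oxy]-1-chloroethyl}-5-chloro-6,6-dimethylcyclohex-2-en-1-yl]oxy}dimethylsilane | CC1(C)[C@@H](Cl)CC=C([C@H](Cl)CO[Si](C)(C)C(C)(C)C)[C@H]1O[Si](C)(C)C(C)(C)C | intermediate
15 | (1S,5S)-5-chloro-2-[(1S)-1-chloro-2-hydroxyethyl]-6,6-dimethylcyclohex-2-en-1-ol | CC1(C)[C@@H](Cl)CC=C([C@H](Cl)CO)[C@H]1O | intermediate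
16 | (4S,6R)-6-bromo-1-[(1S)-2-bromo-1-chloroethyl]-4-chloro-5,5-dimethylcyclohex-1-ene | CC1(C)[C@@H](Cl)CC=C([C@H](Cl)CBr)[C@@H]1Br | target

**Totals**

Total step count: 11. Longest linear sequence: 11 steps (1 to 16; 9 is a purchased reagent).

**Steps most likely to fail**

Step 11. The ring hydroxyl sits on a neopentyl-type allylic carbon, so bromide may enter at the unhindered ring CH with a shift of the double bond (SN2' transposition) instead of displacing directly. Ether closure between the two oxygens is a second leak. The fallback never substitutes at the hindered carbon and sets out from 7.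

- Phenyl isocyanate and Et3N give (1S,5S)-2-bromo-5-chloro-6,6-dimethylcyclohex-2-en-1-yl N-phenylcarbamate F1.
- Deprotonation with MeLi, then CuI, PPh3 and PhMe2SiLi, should deliver silicon by carbamate-directed syn-SN2' substitution to the ring CH on the face the oxygen leaves, cis to chlorine, giving [(1R,5S)-2-bromo-5-chloro-4,4-dimethylcyclohex-2-en-1-yl]dimethyl(phenyl)silane F2.
- Bromine–lithium exchange (t-BuLi, −78 °C) gives {(4S,6R)-4-chloro-6-[dimethyl(phenyl)silyl]-3,3-dimethylcyclohex-1-en-1-yl}lithium F3, which adds to 9 to give the lithium hemiaminal adduct F4 and, after work-up, 2-[(tert-butyldimethylsilyl)oxy]-1-{(4S,6R)-4-chloro-6-[dimethyl(phenyl)silyl]-3,3-dimethylcyclohex-1-en-1-yl}ethan-1-one F5.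
- Reduction as in step 8 gives (1R)-2-[(tert-butyldimethylsilyl)oxy]-1-{(4S,6R)-4-chloro-6-[dimethyl(phenyl)silyl]-3,3-dimethylcyclohex-1-en-1-yl}ethan-1-ol F6.
- PPh3/hexachloroacetone gives tert-butyl{(2S)-2-chloro-2-{(4S,6R)-4-chloro-6-[dimethyl(phenyl)silyl]-3,3-dimethylcyclohex-1-en-1-yl}ethoxy}dimethylsilane F7; here an SN2' attack would have to hit the alkene carbon next to CMe2, so direct substitution is favoured.
- Pyridinium p-toluenesulfonate in MeOH frees (2S)-2-chloro-2-{(4S,6R)-4-chloro-6-[dimethyl(phenyl)silyl]-3,3-dimethylcyclohex-1-en-1-yl}ethan-1-ol F8.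
- CBr4/PPh3 gives {(1R,5S)-2-[(1S)-2-bromo-1-chloroethyl]-5-chloro-4,4-dimethylcyclohex-2-en-1-yl}dimethyl(phenyl)silane F9.
- N-bromosuccinimide in CH2Cl2 at −78 °C should then effect anti-SE2' bromodesilylation: bromine enters at the carbon next to CMe2 on the face opposite silicon (trans to chlorine) and the double bond returns to its place, which gives 16 directly.

Step 9. Chloride may enter at the ring CH with the double bond moving to the exocyclic position (allylic transposition), or the centre may partly ionise and lose configuration. The fallback forms the C–Cl bond by epoxide opening and sets out from 13.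

- Pyridinium p-toluenesulfonate in MeOH cleaves the primary silyl ether to (1R)-1-{(4S,6R)-6-[(tert-butyldimethylsilyl)oxy]-4-chloro-5,5-dimethylcyclohex-1-en-1-yl}ethane-1,2-diol F10.
- Mitsunobu cyclodehydration (PPh3, diisopropyl azodicarboxylate) closes tert-butyl{[(1R,5S)-5-chloro-6,6-dimethyl-2-[(2R)-oxiran-2-yl]cyclohex-2-en-1-yl]oxy}dimethylsilane F11 with retention at the carbinol carbon.
- TiCl4 in CH2Cl2 at −78 °C should open the vinyl epoxide at the allylic carbon with inversion to (2S)-2-{(4S,6S)-6-[(tert-butyldimethylsilyl)oxy]-4-chloro-5,5-dimethylcyclohex-1-en-1-yl}-2-chloroethan-1-ol F12.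
- HF·pyridine then removes the ring silyl group and the route is rejoined at 15.

Step 2. Backside attack at the carbinol carbon next to the quaternary centre may be too slow, so that elimination or skeletal rearrangement takes over. The fallback delivers chloride from the front side and sets out from 1.

- Reduction as in step 1 but with the (R)-configured oxazaborolidine gives (S)-3-hydroxy-2,2-dimethylcyclopentan-1-one F13.
- SOCl2 converts it into (S)-2,2-dimethyl-3-oxocyclopentyl chlorosulfite F14.
- Catalytic TiCl4 at −78 °C should collapse F14 with retention (SNi-type front-side delivery), which rejoins the route at 3.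

**Further compounds**

F1 | step 11 | (1S,5S)-2-bromo-5-chloro-6,6-dimethylcyclohex-2-en-1-yl N-phenylcarbamate | CC1(C)[C@@H](Cl)CC=C(Br)[C@H]1OC(=O)Nc1ccccc1
F2 | step 11 | [(1R,5S)-2-bromo-5-chloro-4,4-dimethylcyclohex-2-en-1-yl]dimethyl(phenyl)silane | CC1(C)[C@@H](Cl)C[C@@H]([Si](C)(C)c2ccccc2)C(Br)=C1
F3 | step 11 | {(4S,6R)-4-chloro-6-[dimethyl(phenyl)silyl]-3,3-dimethylcyclohex-1-en-1-yl}lithium | CC1(C)[C@@H](Cl)C[C@@H]([Si](C)(C)c2ccccc2)C([Li])=C1
F4 | step 11 | lithium 2-[(tert-butyldimethylsilyl)oxy]-1-{(4S,6R)-4-chloro-6-[dimethyl(phenyl)silyl]-3,3-dimethylcyclohex-1-en-1-yl}-1-[methoxy(methyl)amino]ethan-1-olate | CC1(C)[C@@H](Cl)C[C@@H]([Si](C)(C)c2ccccc2)C(C(O[Li])(CO[Si](C)(C)C(C)(C)C)N(C)OC)=C1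
F5 | step 11 | 2-[(tert-butyldimethylsilyl)oxy]-1-{(4S,6R)-4-chloro-6-[dimethyl(phenyl)silyl]-3,3-dimethylcyclohex-1-en-1-yl}ethan-1-one | CC1(C)[C@@H](Cl)C[C@@H]([Si](C)(C)c2ccccc2)C(C(=O)CO[Si](C)(C)C(C)(C)C)=C1
F6 | step 11 | (1R)-2-[(tert-butyldimethylsilyl)oxy]-1-{(4S,6R)-4-chloro-6-[dimethyl(phenyl)silyl]-3,3-dimethylcyclohex-1-en-1-yl}ethan-1-ol | CC1(C)[C@@H](Cl)C[C@@H]([Si](C)(C)c2ccccc2)C([C@@H](O)CO[Si](C)(C)C(C)(C)C)=C1
F7 | step 11 | tert-butyl{(2S)-2-chloro-2-{(4S,6R)-4-chloro-6-[dimethyl(phenyl)silyl]-3,3-dimethylcyclohex-1-en-1-yl}ethoxy}dimethylsilane | CC1(C)[C@@H](Cl)C[C@@H]([Si](C)(C)c2ccccc2)C([C@H](Cl)CO[Si](C)(C)C(C)(C)C)=C1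
F8 | step 11 | (2S)-2-chloro-2-{(4S,6R)-4-chloro-6-[dimethyl(phenyl)silyl]-3,3-dimethylcyclohex-1-en-1-yl}ethan-1-ol | CC1(C)[C@@H](Cl)C[C@@H]([Si](C)(C)c2ccccc2)C([C@H](Cl)CO)=C1
F9 | step 11 | {(1R,5S)-2-[(1S)-2-bromo-1-chloroethyl]-5-chloro-4,4-dimethylcyclohex-2-en-1-yl}dimethyl(phenyl)silane | CC1(C)[C@@H](Cl)C[C@@H]([Si](C)(C)c2ccccc2)C([C@H](Cl)CBr)=C1
F10 | step 9 | (1R)-1-{(4S,6R)-6-[(tert-butyldimethylsilyl)oxy]-4-chloro-5,5-dimethylcyclohex-1-en-1-yl}ethane-1,2-diol | CC1(C)[C@@H](Cl)CC=C([C@@H](O)CO)[C@H]1O[Si](C)(C)C(C)(C)C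
F11 | step 9 | tert-butyl{[(1R,5S)-5-chloro-6,6-dimethyl-2-[(2R)-oxiran-2-yl]cyclohex-2-en-1-yl]oxy}dimethylsilane | CC1(C)[C@@H](Cl)CC=C([C@@H]2CO2)[C@H]1O[Si](C)(C)C(C)(C)C
F12 | step 9 | (2S)-2-{(4S,6S)-6-[(tert-butyldimethylsilyl)oxy]-4-chloro-5,5-dimethylcyclohex-1-en-1-yl}-2-chloroethan-1-ol | CC1(C)[C@@H](Cl)CC=C([C@H](Cl)CO)[C@H]1O[Si](C)(C)C(C)(C)C
F13 | step 2 | (S)-3-hydroxy-2,2-dimethylcyclopentan-1-one | CC1(C)[C@@H](O)CCC1=O
F14 | step 2 | (S)-2,2-dimethyl-3-oxocyclopentyl chlorosulfite | CC1(C)[C@@H](OS(Cl)=O)CCC1=O
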